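**Retrosynthetic overview** (eremophilane numbering: C5 = methyl-bearing ring-fusion carbon, C10 = ring-fusion CH, C7 = isopropenyl carbon, C8 = ketone, C9 = carbinol, C3 = acyloxy carbon; ring A = C5–C10, ring B = C1–C5/C10)
1. Target 29 ⇒ esterification of the C3 alcohol of cis-decalin 18 with acid 27, then O9 desilylation.
2. 18 ⇒ monocyclic oxalate 16 by one SmI2 cascade: C5–C10 first (ring B, 6-exo radical conjugate addition), then C7–C8 (ring A, allylsamarium acyl substitution that opens the lactone).
3. Enabling feature: in the cis-fused target O3 and C9 are 1,4-cis on ring B, and C8 is a carbonyl next to the isopropenyl-bearing C7. C8 can therefore be tied to O3 as a seven-membered 2-silyloxy-2-enoate lactone (O3, C8, C9, C10, C1, C2, C3), which activates C10, fixes the 10βH fusion, holds C8 at the acyl level and frees O3 when ring A closes.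
4. 16 ⇒ diol sulfone 10 + acid 13 (esterification, ring-closing metathesis, oxalate) ⇒ methyl ketone 6 (oxirane, opening by lithiated sulfone 8) ⇒ Evans syn-aldol of 1 and 2 (sets C3 and C4).
5. 27 ⇒ methyl (R)-2-hydroxybutanoate 19 (reduction/Wittig) + angelic acid 24.

Key step: step 12

Remark: the future C5 and the sulfonyl-bearing carbon are carried as epimer mixtures in 7–17 because step 12 erases both; C7 and C9 of 18, both α to the ketone, are assumed to settle diequatorial under the basic samarium alkoxide conditions of step 12.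

Step 1
Reactants: 1 (S)-4-benzyl-3-propionyloxazolidin-2-one; 2 pent-4-enal
Product: 3 (S)-4-benzyl-3-[(2S,3R)-3-hydroxy-2-methylhept-6-enoyl]oxazolidin-2-one
Conditions: Bu2BOTf, i-Pr2NEt, CH2Cl2, −78 → 0 °C; then pH 7 buffer, MeOH, H2O2
Reagents that add atoms: none
Why: Evans syn-aldol reaction, in which the Z boron enolate should react through a chair Zimmerman–Traxler transition state on the face left open by the benzyl group and so set the future C4 and C3 centres as the (2S,3R) syn pair.

Step 2
Reactants: 3
Product: 4 (2S,3R)-3-hydroxy-N-methoxy-N,2-dimethylhept-6-enamide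
Conditions: MeNH(OMe)·HCl, AlMe3, CH2Cl2, 0 → 25 °C
Reagents that add atoms: N,O-dimethylhydroxylamine hydrochloride, CNOC.Cl
Why: aluminium amide transamidation of the imide to the Weinreb amide should release the auxiliary without touching either stereocentre.

Step 3
Reactants: 4
Product: 5 (2S,3R)-N-methoxy-N,2-dimethyl-3-(triethylsilyloxy)hept-6-enamide
Conditions: Et3SiCl, imidazole, DMF, 0 °C
Reagents that add atoms: chlorotriethylsilane, CC[Si](Cl)(CC)CC
Why: routine silylation masks the secondary alcohol so that the following organometallic steps cannot trigger retro-aldol cleavage.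

Step 4
Reactants: 5
Product: 6 (3S,4R)-3-methyl-4-(triethylsilyloxy)oct-7-en-2-one
Conditions: MeMgBr, THF, 0 °C
Reagents that add atoms: methylmagnesium bromide, C[Mg]Br
Why: Weinreb ketone synthesis, whose chelated tetrahedral intermediate stops at the ketone stage, should give the methyl ketone (future C5 and C14) without epimerising C4.

Step 5
Reactants: 6
Product: 7 2-methyl-2-[(2S,3R)-3-(triethylsilyloxy)hept-6-en-2-yl]oxirane (both epimers at the oxirane carbon)
Conditions: ICH2Cl, MeLi·LiBr, THF, −78 → 25 °C
Reagents that add atoms: chloroiodomethane, ClCI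
Why: halomethyllithium epoxidation (Darzens-type), in which chloromethyllithium made in situ should add to the ketone at −78 °C faster than it enolises it and the chlorohydrin alkoxide should close to the oxirane on warming, the new quaternary centre forming as an inconsequential epimer mixture.

Step 6
Reactants: 7; 8 2-methylallyl phenyl sulfone
Product: 9 (6S,7R)-2,5,6-trimethyl-3-(phenylsulfonyl)-7-(triethylsilyloxy)undeca-1,10-dien-5-ol (epimers at C3 and C5 of the chain)
Conditions: 8, n-BuLi, THF, −78 °C; then 7, DMPU, −78 → 25 °C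
Reagents that add atoms: none
Why: SN2 opening of the oxirane at its CH2 terminus by the α-sulfonyl allyl carbanion should give the tertiary alcohol and bring in C6, C7 and the isopropenyl carbons, the sulfonyl-bearing centre being a further inconsequential mixture.

Step 7
Reactants: 9
Product: 10 (6S,7R)-2,5,6-trimethyl-3-(phenylsulfonyl)undeca-1,10-diene-5,7-diol
Conditions: PPTS (cat.), MeOH, 25 °C
Reagents that add atoms: none
Why: acid-catalysed methanolysis should remove the triethylsilyl ether selectively, the tertiary alcohol and the allylic sulfone being inert.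

Step 8
Reactants: 11 pyruvic acid
Product: 13 2-[(tert-butyldimethylsilyl)oxy]acrylic acid, via bis-silyl ester 12 (not isolated)
Conditions: t-BuMe2SiOTf, Et3N, CH2Cl2, 0 °C; then K2CO3 (cat.), MeOH, 0 °C
Reagents that add atoms: tert-butyldimethylsilyl trifluoromethanesulfonate, CC(C)(C)[Si](C)(C)OS(=O)(=O)C(F)(F)F
Why: soft enolisation and silylation of pyruvic acid should give the silyl enol ether silyl ester, whose far more labile silyl ester is then cleaved selectively by methanolysis.

Step 9
Reactants: 10; 13
Product: 14 (6S,7R)-5-hydroxy-2,5,6-trimethyl-3-(phenylsulfonyl)undeca-1,10-dien-7-yl 2-[(tert-butyldimethylsilyl)oxy]acrylate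
Conditions: EDC·HCl, DMAP (cat.), CH2Cl2, 0 → 25 °C
Reagents that add atoms: none
Why: Steglich esterification should acylate the secondary C3 hydroxyl selectively over the hindered tertiary one.

Step 10
Reactants: 14
Product: 15 (7R)-3-[(tert-butyldimethylsilyl)oxy]-7-[(2S)-3-hydroxy-3,6-dimethyl-5-(phenylsulfonyl)hept-6-en-2-yl]-6,7-dihydrooxepin-2(5H)-one
Conditions: second-generation Hoveyda–Grubbs catalyst RuCl2(H2IMes)(=CH-C6H4-2-O-i-Pr) (cat.), toluene, 80 °C, high dilution
Reagents that add atoms: none
Why: ring-closing metathesis between the terminal vinyl group and the 2-silyloxyacrylate should close the seven-membered unsaturated lactone, whose ring size enforces the cis alkene, while the hindered isopropenyl group next to the sulfone stays out.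

Step 11
Reactants: 15
Product: 16 1,3-dioxoisoindolin-2-yl (2S)-2-[(7R)-3-[(tert-butyldimethylsilyl)oxy]-2-oxo-2,5,6,7-tetrahydrooxepin-7-yl]-3,6-dimethyl-5-(phenylsulfonyl)hept-6-en-3-yl oxalate
Conditions: (COCl)2, N-hydroxyphthalimide, THF, 25 °C, concentrate; then 15, Et3N, DMAP (cat.), CH2Cl2, 0 °C
Reagents that add atoms: oxalyl chloride, O=C(Cl)C(=O)Cl; N-hydroxyphthalimide, O=C1c2ccccc2C(=O)N1O
Why: acylation of the tertiary alcohol with preformed chloro N-phthalimidoyl oxalate should give the redox-active oxalate that serves as the precursor of the tertiary C5 radical.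

Step 12
Reactants: 16
Product: 18 (1R,3R,4aR,5R,6R,8aS)-1-[(tert-butyldimethylsilyl)oxy]-6-hydroxy-4a,5-dimethyl-3-(prop-1-en-2-yl)octahydronaphthalen-2(1H)-one, via bicyclic lactone 17 (not isolated)
Conditions: SmI2 (0.1 M in THF, slow addition), t-BuOH, THF, 25 °C; then HMPA, further SmI2, −78 → −20 °C; aq. NH4Cl
Reagents that add atoms: none
Why: Proposed new method: SmI2 should reduce the N-phthalimidoyl oxalate, which fragments (phthalimide, two CO2) to the tertiary C5 radical; this adds 6-exo-trig to C10 of the captodative 2-silyloxy-enoate (ring B), and the C9 radical is reduced to the samarium enolate and protonated by t-BuOH to give 17. HMPA then switches on reductive cleavage of the allylic sulfone to an allylsamarium, which adds through C7 with allylic transposition to the lactone carbonyl C8 in a six-membered Barbier-type nucleophilic acyl substitution (6-exo-trig at C=O) that closes ring A, creates the isopropenyl group, leaves C8 as the ketone and frees the C3 alkoxide. The closest known reaction types are the reductive fragmentation of tert-alkyl N-phthalimidoyl oxalates with Giese trapping, sequenced SmI2 conjugate addition/nucleophilic acyl substitution of halo esters, and SmI2–HMPA Barbier reactions of allylic sulfones. C3 and C4 come in with 16, and because C5 is tethered through C4–C3 to the seven-membered lactone it can reach C10 only on the face syn to C4, through a boat-like 2-oxabicyclo[3.2.2]nonanone transition state, so O3 and C9 end cis on ring B, which is the 10βH cis-decalin fusion. At C5 the methyl group is expected to take the position eclipsing the C4 methyl group so that C6 lies under the lactone bridge, and only this epimer can bring C7 to C8, so ring-A closure filters out the wrong C5 epimer, while C7 and C9, α to the new ketone, settle equatorial. The step needs the oxalate to be reduced before the enoate and the sulfone, which its much easier reduction and the absence of HMPA in the first stage should secure, and it needs radical closure to outrun further reduction, which slow addition of SmI2 should secure.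

Step 13
Reactants: 19 methyl (R)-2-hydroxybutanoate
Product: 20 methyl (R)-2-[(tert-butyldimethylsilyl)oxy]butanoate
Conditions: t-BuMe2SiCl, imidazole, DMF, 25 °C
Reagents that add atoms: tert-butyldimethylsilyl chloride, CC(C)(C)[Si](C)(C)Cl
Why: routine silylation protects the secondary alcohol for the reduction and olefination that follow.

Step 14
Reactants: 20
Product: 22 tert-butyl (R,E)-4-[(tert-butyldimethylsilyl)oxy]hex-2-enoate, via aldehyde 21 (not isolated)
Conditions: i-Bu2AlH, CH2Cl2, −78 °C; then Ph3P=CHCO2t-Bu, −78 → 25 °C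
Reagents that add atoms: tert-butyl (triphenylphosphoranylidene)acetate, CC(C)(C)OC(=O)C=P(c1ccccc1)(c1ccccc1)c1ccccc1
Why: half-reduction of the ester followed by in situ Wittig olefination with the stabilised ylide should give the E enoate without isolating the configurationally labile α-silyloxy aldehyde.

Step 15
Reactants: 22
Product: 23 tert-butyl (R,E)-4-hydroxyhex-2-enoate
Conditions: HF·pyridine, THF, 0 → 25 °C
Reagents that add atoms: none
Why: fluoride-mediated desilylation under non-basic conditions should free the allylic alcohol, and the E geometry precludes lactonisation.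

Step 16
Reactants: 23; 24 angelic acid [(Z)-2-methylbut-2-enoic acid]
Product: 26 tert-butyl (R,E)-4-[(Z)-2-methylbut-2-enoyloxy]hex-2-enoate, via mixed anhydride 25 (not isolated)
Conditions: 24, 2,4,6-trichlorobenzoyl chloride, Et3N, toluene, 25 °C; then 23, 80 °C
Reagents that add atoms: none
Why: Yamaguchi-type mixed-anhydride esterification run without DMAP, the mode in which angelates are expected to form without isomerisation to tiglates.

Step 17
Reactants: 26
Product: 27 (R,E)-4-[(Z)-2-methylbut-2-enoyloxy]hex-2-enoic acid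
Conditions: CF3CO2H, CH2Cl2, 0 °C
Reagents that add atoms: none
Why: acidolysis of the tert-butyl ester with loss of isobutene should free the acid while leaving the angelate and the allylic acyloxy group alone.

Step 18
Reactants: 18; 27
Product: 28 (3R,4R,5R,7R,9R,10S)-9-[(tert-butyldimethylsilyl)oxy]-8-oxoeremophil-11-en-3-yl (R,E)-4-[(Z)-2-methylbut-2-enoyloxy]hex-2-enoate
Conditions: EDC·HCl, DMAP (cat.), CH2Cl2, 0 °C
Reagents that add atoms: none
Why: Steglich esterification of the equatorial secondary C3 hydroxyl proceeds with retention, and low temperature with substoichiometric DMAP should limit angelate isomerisation and enolisation of the ketone.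

Step 19
Reactants: 28
Product: 29 target CNP0190706.1, (3R,4R,5R,7R,9R,10S)-9-hydroxy-8-oxoeremophil-11-en-3-yl (R,E)-4-[(Z)-2-methylbut-2-enoyloxy]hex-2-enoate
Conditions: HF·pyridine, pyridine, THF, 0 °C
Reagents that add atoms: none
Why: buffered fluoride cleavage of the silyl ether should unveil the α-ketol without acyl migration or conjugation of the isopropenyl group.

**Compound list**
1 | (S)-4-benzyl-3-propionyloxazolidin-2-one | CCC(=O)N1C(=O)OC[C@@H]1Cc1ccccc1 | starting material
2 | pent-4-enal | C=CCCC=O | starting material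
3 | (S)-4-benzyl-3-[(2S,3R)-3-hydroxy-2-methylhept-6-enoyl]oxazolidin-2-one | C=CCC[C@@H](O)[C@H](C)C(=O)N1C(=O)OC[C@@H]1Cc1ccccc1 | intermediate
4 | (2S,3R)-3-hydroxy-N-methoxy-N,2-dimethylhept-6-enamide | C=CCC[C@@H](O)[C@H](C)C(=O)N(C)OC | intermediate
5 | (2S,3R)-N-methoxy-N,2-dimethyl-3-(triethylsilyloxy)hept-6-enamide | C=CCC[C@@H](O[Si](CC)(CC)CC)[C@H](C)C(=O)N(C)OC | intermediate
6 | (3S,4R)-3-methyl-4-(triethylsilyloxy)oct-7-en-2-one | C=CCC[C@@H](O[Si](CC)(CC)CC)[C@H](C)C(C)=O | intermediate
7 | 2-methyl-2-[(2S,3R)-3-(triethylsilyloxy)hept-6-en-2-yl]oxirane (epimers at the oxirane carbon) | C=CCC[C@@H](O[Si](CC)(CC)CC)[C@H](C)C1(C)CO1 | intermediate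
8 | 2-methylallyl phenyl sulfone | CC(=C)CS(=O)(=O)c1ccccc1 | starting material
9 | (6S,7R)-2,5,6-trimethyl-3-(phenylsulfonyl)-7-(triethylsilyloxy)undeca-1,10-dien-5-ol (epimers at C3, C5) | C=CCC[C@@H](O[Si](CC)(CC)CC)[C@H](C)C(C)(O)CC(C(C)=C)S(=O)(=O)c1ccccc1 | intermediate
10 | (6S,7R)-2,5,6-trimethyl-3-(phenylsulfonyl)undeca-1,10-diene-5,7-diol (epimers at C3, C5) | C=CCC[C@@H](O)[C@H](C)C(C)(O)CC(C(C)=C)S(=O)(=O)c1ccccc1 | intermediate
11 | pyruvic acid | CC(=O)C(=O)O | starting material
12 | tert-butyldimethylsilyl 2-[(tert-butyldimethylsilyl)oxy]acrylate | C=C(O[Si](C)(C)C(C)(C)C)C(=O)O[Si](C)(C)C(C)(C)C | intermediate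
13 | 2-[(tert-butyldimethylsilyl)oxy]acrylic acid | C=C(O[Si](C)(C)C(C)(C)C)C(=O)O | intermediate
14 | (6S,7R)-5-hydroxy-2,5,6-trimethyl-3-(phenylsulfonyl)undeca-1,10-dien-7-yl 2-[(tert-butyldimethylsilyl)oxy]acrylate | C=CCC[C@@H](OC(=O)C(=C)O[Si](C)(C)C(C)(C)C)[C@H](C)C(C)(O)CC(C(C)=C)S(=O)(=O)c1ccccc1 | intermediate
15 | (7R)-3-[(tert-butyldimethylsilyl)oxy]-7-[(2S)-3-hydroxy-3,6-dimethyl-5-(phenylsulfonyl)hept-6-en-2-yl]-6,7-dihydrooxepin-2(5H)-one | O=C1O[C@H](CCC=C1O[Si](C)(C)C(C)(C)C)[C@H](C)C(C)(O)CC(C(C)=C)S(=O)(=O)c1ccccc1 | intermediate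
16 | 1,3-dioxoisoindolin-2-yl (2S)-2-[(7R)-3-[(tert-butyldimethylsilyl)oxy]-2-oxo-2,5,6,7-tetrahydrooxepin-7-yl]-3,6-dimethyl-5-(phenylsulfonyl)hept-6-en-3-yl oxalate | O=C1O[C@H](CCC=C1O[Si](C)(C)C(C)(C)C)[C@H](C)C(C)(OC(=O)C(=O)ON2C(=O)c3ccccc3C2=O)CC(C(C)=C)S(=O)(=O)c1ccccc1 | intermediate
17 | (1R,5S,6R,7R)-4-[(tert-butyldimethylsilyl)oxy]-6,7-dimethyl-6-[3-methyl-2-(phenylsulfonyl)but-3-en-1-yl]-2-oxabicyclo[3.2.2]nonan-3-one (epimers at C4 and the sulfonyl carbon) | O=C1O[C@@H]2CC[C@H](C1O[Si](C)(C)C(C)(C)C)[C@](C)(CC(C(C)=C)S(=O)(=O)c1ccccc1)[C@H]2C | intermediate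
18 | (1R,3R,4aR,5R,6R,8aS)-1-[(tert-butyldimethylsilyl)oxy]-6-hydroxy-4a,5-dimethyl-3-(prop-1-en-2-yl)octahydronaphthalen-2(1H)-one | C=C(C)[C@H]1C[C@@]2(C)[C@H](CC[C@@H](O)[C@@H]2C)[C@@H](O[Si](C)(C)C(C)(C)C)C1=O | intermediate
19 | methyl (R)-2-hydroxybutanoate | CC[C@@H](O)C(=O)OC | starting material
20 | methyl (R)-2-[(tert-butyldimethylsilyl)oxy]butanoate | CC[C@@H](O[Si](C)(C)C(C)(C)C)C(=O)OC | intermediate
21 | (R)-2-[(tert-butyldimethylsilyl)oxy]butanal | CC[C@@H](O[Si](C)(C)C(C)(C)C)C=O | intermediate
22 | tert-butyl (R,E)-4-[(tert-butyldimethylsilyl)oxy]hex-2-enoate | CC[C@@H](O[Si](C)(C)C(C)(C)C)/C=C/C(=O)OC(C)(C)C | intermediate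
23 | tert-butyl (R,E)-4-hydroxyhex-2-enoate | CC[C@@H](O)/C=C/C(=O)OC(C)(C)C | intermediate
24 | angelic acid | C/C=C(/C)C(=O)O | starting material
25 | (Z)-2-methylbut-2-enoic 2,4,6-trichlorobenzoic anhydride | C/C=C(/C)C(=O)OC(=O)c1c(Cl)cc(Cl)cc1Cl | intermediate
26 | tert-butyl (R,E)-4-[(Z)-2-methylbut-2-enoyloxy]hex-2-enoate | CC[C@@H](OC(=O)/C(C)=C\C)/C=C/C(=O)OC(C)(C)C | intermediate
27 | (R,E)-4-[(Z)-2-methylbut-2-enoyloxy]hex-2-enoic acid | CC[C@@H](OC(=O)/C(C)=C\C)/C=C/C(=O)O | intermediate
28 | (3R,4R,5R,7R,9R,10S)-9-[(tert-butyldimethylsilyl)oxy]-8-oxoeremophil-11-en-3-yl (R,E)-4-[(Z)-2-methylbut-2-enoyloxy]hex-2-enoate | C=C(C)[C@H]1C[C@@]2(C)[C@H](CC[C@@H](OC(=O)/C=C/[C@@H](CC)OC(=O)/C(C)=C\C)[C@@H]2C)[C@@H](O[Si](C)(C)C(C)(C)C)C1=O | intermediate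
29 | CNP0190706.1, (3R,4R,5R,7R,9R,10S)-9-hydroxy-8-oxoeremophil-11-en-3-yl (R,E)-4-[(Z)-2-methylbut-2-enoyloxy]hex-2-enoate | C=C(C)[C@H]1C[C@@]2(C)[C@H](CC[C@@H](OC(=O)/C=C/[C@@H](CC)OC(=O)/C(C)=C\C)[C@@H]2C)[C@@H](O)C1=O | target

**Step count**
Total steps: 19. Longest linear sequence: 13 steps (steps 1–7, 9–12, 18, 19).

**Steps most likely to fail**

Step 12 (proposed cascade). The alkoxycarbonyl or tertiary radical may be reduced before fragmentation and 6-exo closure. The radical may attack on the face that leaves C6 away from the lactone bridge, and that epimer cannot close ring A. The allylsamarium may be protonated before acyl substitution, or the α-silyloxy group may be lost reductively once the ketone exists. The fallback separates the two bond formations into known reactions, sets out from 16 and returns at 18. Visible-light reductive fragmentation and Giese cyclisation of 16 (Ru(bpy)3(PF6)2 cat., Hantzsch ester, i-Pr2NEt·HBF4, THF/CH2Cl2, blue light) would give bicyclic lactone 17, now isolated. LiN(SiMe3)2 (THF, −78 → 0 °C) would then form the α-sulfonyl carbanion, which acylates C8 in a Dieckmann-type step and opens the lactone to the β-keto sulfone F1. Reductive desulfonylation with Al(Hg) in THF/H2O would give 18.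

Step 6. Opening of the hindered 2,2-disubstituted oxirane may be slow, the allyl sulfonyl anion may react through its γ-carbon, or the base may isomerise the oxirane to an allylic alcohol. The fallback builds the same carbon chain by aldol chemistry, sets out from 6 and returns at 9. Kinetic enolisation of 6 (LiN(i-Pr)2, THF, −78 °C) and addition to methacrolein would give the aldol adduct F2. MeLi/CeCl3 (THF, −78 °C) would give the diol F3. PhSSPh/PBu3 in pyridine would convert the secondary allylic alcohol into the allylic sulfide F4. Oxidation at sulfur with H2O2 and (NH4)6Mo7O24 (cat.) in EtOH would give 9.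

Step 16. The Z double bond of the activated angeloyl unit may isomerise to the E (tigloyl) isomer, or acylation of the allylic alcohol may stall. The fallback makes the Z alkene by olefination after the ester bond exists, sets out from 23 and returns at 26. Esterification of 23 with 2-[bis(2,2,2-trifluoroethoxy)phosphoryl]propanoic acid (DCC, DMAP cat., CH2Cl2) would give the phosphonate ester F5. Still–Gennari olefination with acetaldehyde (KN(SiMe3)2, 18-crown-6, THF, −78 °C) should then give the Z-configured 26.

**Further compounds**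
F1 | step 12 | (4aR,5R,6R,8aS)-1-[(tert-butyldimethylsilyl)oxy]-6-hydroxy-4a,5-dimethyl-3-(phenylsulfonyl)-3-(prop-1-en-2-yl)octahydronaphthalen-2(1H)-one (epimers at C1, C3) | C=C(C)C1(S(=O)(=O)c2ccccc2)C[C@@]2(C)[C@H](CC[C@@H](O)[C@@H]2C)C(O[Si](C)(C)C(C)(C)C)C1=O
F2 | step 6 | (6S,7R)-3-hydroxy-2,6-dimethyl-7-(triethylsilyloxy)undeca-1,10-dien-5-one | C=CCC[C@@H](O[Si](CC)(CC)CC)[C@H](C)C(=O)CC(O)C(C)=C
F3 | step 6 | (6S,7R)-2,5,6-trimethyl-7-(triethylsilyloxy)undeca-1,10-diene-3,5-diol | C=CCC[C@@H](O[Si](CC)(CC)CC)[C@H](C)C(C)(O)CC(O)C(C)=C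
F4 | step 6 | (6S,7R)-2,5,6-trimethyl-3-(phenylsulfanyl)-7-(triethylsilyloxy)undeca-1,10-dien-5-ol | C=CCC[C@@H](O[Si](CC)(CC)CC)[C@H](C)C(C)(O)CC(Sc1ccccc1)C(C)=C
F5 | step 16 | tert-butyl (R,E)-4-({2-[bis(2,2,2-trifluoroethoxy)phosphoryl]propanoyl}oxy)hex-2-enoate | CC[C@@H](OC(=O)C(C)P(=O)(OCC(F)(F)F)OCC(F)(F)F)/C=C/C(=O)OC(C)(C)C
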